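**Assumption:** the SMILES is read as the (4aS,8aS) trans-decalin of the normal drimane series (the configuration of (+)-sclareolide) with both side-chain alkenes E. Below, Dr = (4aS,8aS)-2,5,5,8a-tetramethyl-3,4,4a,5,6,7,8,8a-octahydronaphthalen-1-yl.

## Retrosynthetic overview

1. Rings A and B, with both stereocentres, are bought intact as (+)-sclareolide; only the side chain and the butenolide (ring C) are built.
2. Last disconnection: the butenolide C4–C5 and O1–C2 bonds, giving a dienynal plus formaldehyde. A carbene catalyst makes the ynal β-carbon nucleophilic (allenolate, homoenolate polarity); it attacks CH2O and the new alkoxide closes the lactone.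
3. Dienynal → (E,E)-chlorodienol + propynal diethyl acetal (Sonogashira coupling, then acetal hydrolysis).
4. Trisubstituted (E)-allylic alcohol → homodrimanyl Grignard reagent + (E)-5-chloropent-4-en-2-yn-1-ol by alkoxide-directed anti-carbomagnesiation, which fixes the alkene geometry.
5. Ring order: A/B from the chiral pool (ring alkene moved to the tetrasubstituted position in the first step); ring C is formed last.

## Route

Step 1
Reactants: 1 (+)-sclareolide
Product: 2 methyl 2-Dr-acetate
Conditions: conc. H2SO4, MeOH, reflux, 24 h; minor alkene isomers removed on AgNO3-impregnated silica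
Reagents that add atoms: methanol (CO)
Why: Acid-mediated lactone methanolysis with ionisation at the tertiary C–O carbon and E1 loss of a proton (Fischer esterification/E1 dehydration) under equilibrating conditions funnels to the tetrasubstituted ring alkene, while the two ring-fusion stereocentres are untouched.

Step 2
Reactants: 2 methyl 2-Dr-acetate
Product: 3 2-Dr-ethan-1-ol
Conditions: LiAlH4, THF, 0 °C → rt
Reagents that add atoms: none
Why: Standard hydride reduction of an ester to the primary alcohol; the isolated tetrasubstituted alkene is inert to LiAlH4.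

Step 3
Reactants: 3 2-Dr-ethan-1-ol
Product: 4 1-bromo-2-Dr-ethane
Conditions: CBr4, PPh3, CH2Cl2, 0 °C
Reagents that add atoms: carbon tetrabromide (BrC(Br)(Br)Br)
Why: Appel reaction, an SN2 displacement of the alkoxyphosphonium by bromide at the unhindered primary carbon under neutral conditions, so the ring alkene does not migrate.

Step 4
Reactants: 5 (E)-1,2-dichloroethene (5 equiv); 6 prop-2-yn-1-ol
Product: 7 (E)-5-chloropent-4-en-2-yn-1-ol
Conditions: Pd(PPh3)4 (5 mol %), CuI (10 mol %), n-BuNH2, Et2O, rt
Reagents that add atoms: none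
Why: Sonogashira coupling; the excess dihalide enforces mono-coupling and the E geometry is retained through oxidative addition and reductive elimination.

Step 5
Reactants: 4 1-bromo-2-Dr-ethane; 7 (E)-5-chloropent-4-en-2-yn-1-ol
Product: 11 (2E,4E)-5-chloro-2-(2-Dr-ethyl)penta-2,4-dien-1-ol, via (2-Dr-ethyl)magnesium bromide 8 (not isolated), via bromomagnesium (E)-5-chloropent-4-en-2-yn-1-olate 9 (not isolated), via cyclic vinylmagnesium alkoxide 10 (not isolated)
Conditions: (a) 4, Mg, THF, rt; (b) 7 (1.5 equiv), EtMgBr (1.5 equiv), Et2O, −20 °C; (c) combine, CuI (10 mol %), −20 °C → rt, 16 h; then H2O, 0 °C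
Reagents that add atoms: none
Why: Copper-catalysed, alkoxide-directed anti-carbomagnesiation of a propargylic alcohol delivers the alkyl group to the alkyne carbon next to the carbinol and leaves magnesium cis to CH2O in a five-membered chelate, so protonolysis gives the trisubstituted alkene with CH2OH trans to the chlorovinyl group (2E), the vinyl chloride being inert to the Grignard reagent.

Step 6
Reactants: 11 (2E,4E)-5-chloro-2-(2-Dr-ethyl)penta-2,4-dien-1-ol; 12 3,3-diethoxyprop-1-yne
Product: 13 (2E,4E)-8,8-diethoxy-2-(2-Dr-ethyl)octa-2,4-dien-6-yn-1-ol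
Conditions: PdCl2(PhCN)2 (5 mol %), CuI (10 mol %), piperidine, rt → 40 °C
Reagents that add atoms: none
Why: Sonogashira coupling of a 1-chloro-1,3-diene in piperidine proceeds with retention of the 4E geometry and tolerates the free allylic alcohol, the aldehyde being carried as its diethyl acetal.

Step 7
Reactants: 13 (2E,4E)-8,8-diethoxy-2-(2-Dr-ethyl)octa-2,4-dien-6-yn-1-ol
Product: 14 (4E,6E)-9-Dr-7-(hydroxymethyl)nona-4,6-dien-2-ynal
Conditions: TsOH·H2O (10 mol %), acetone–H2O (10:1), 0 °C → rt; used at once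
Reagents that add atoms: water (O)
Why: Acid-catalysed acetal hydrolysis, driven by transacetalisation to acetone, unmasks the conjugated ynal without touching either alkene geometry.

Step 8
Reactants: 14 (4E,6E)-9-Dr-7-(hydroxymethyl)nona-4,6-dien-2-ynal
Product: 17 4-[(1E,3E)-6-Dr-4-(hydroxymethyl)hexa-1,3-dien-1-yl]furan-2(5H)-one, via carbene-bound ynenol 15 (not isolated), via acyl azolium alkoxide 16 (not isolated)
Conditions: 1,3-bis(2,4,6-trimethylphenyl)imidazolium chloride (15 mol %), K2CO3 (20 mol %), LiCl (1.0 equiv), paraformaldehyde (6 equiv), THF, 40 °C, slow addition of 14 over 6 h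
Reagents that add atoms: paraformaldehyde, reacting as formaldehyde (C=O)
Why: Proposed new method: the carbene adds to the ynal carbonyl and proton transfer gives the ynenol 15, an allenolate whose β-carbon (normally the electrophilic position of the ynal) is nucleophilic and attacks formaldehyde, a second electrophilic carbon; tautomerisation gives the unsaturated acyl azolium 16, whose alkoxide closes the five-membered lactone and releases the carbene, this irreversible lactonisation being the only productive exit so that attack through the remote vinylogous positions is not rewarded; the closest known reaction type is the carbene/Lewis acid catalysed formal [3+2] annulation of alkynyl aldehydes with activated ketones to butenolides, supported by carbene-catalysed homoenolate additions of enals to aldehydes and by the use of paraformaldehyde as electrophile in carbene-catalysed hydroxymethylation; no stereocentre is formed and the diene geometry is untouched.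

## Compound list

1 | (+)-sclareolide, (3aR,5aS,9aS,9bR)-3a,6,6,9a-tetramethyldecahydronaphtho[2,1-b]furan-2(1H)-one | CC1(CCC[C@]2([C@H]1CC[C@@]3([C@@H]2CC(=O)O3)C)C)C | starting material
2 | methyl 2-Dr-acetate | CC1=C(CC(=O)OC)[C@@]2(C)CCCC(C)(C)[C@@H]2CC1 | intermediate
3 | 2-Dr-ethan-1-ol | CC1=C(CCO)[C@@]2(C)CCCC(C)(C)[C@@H]2CC1 | intermediate
4 | 1-bromo-2-Dr-ethane | CC1=C(CCBr)[C@@]2(C)CCCC(C)(C)[C@@H]2CC1 | intermediate
5 | (E)-1,2-dichloroethene | Cl/C=C/Cl | starting material
6 | prop-2-yn-1-ol | C#CCO | starting material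
7 | (E)-5-chloropent-4-en-2-yn-1-ol | OCC#C/C=C/Cl | intermediate
8 | (2-Dr-ethyl)magnesium bromide | CC1=C(CC[Mg]Br)[C@@]2(C)CCCC(C)(C)[C@@H]2CC1 | intermediate
9 | bromomagnesium (E)-5-chloropent-4-en-2-yn-1-olate | Br[Mg]OCC#C/C=C/Cl | intermediate
10 | 3-[(E)-2-chloroethenyl]-4-(2-Dr-ethyl)-2,5-dihydro-1,2-oxamagnesole (cyclic vinylmagnesium alkoxide) | CC1=C(CCC2=C(/C=C/Cl)[Mg]OC2)[C@@]2(C)CCCC(C)(C)[C@@H]2CC1 | intermediate
11 | (2E,4E)-5-chloro-2-(2-Dr-ethyl)penta-2,4-dien-1-ol | CC1=C(CC/C(=C\C=C\Cl)CO)[C@@]2(C)CCCC(C)(C)[C@@H]2CC1 | intermediate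
12 | 3,3-diethoxyprop-1-yne | C#CC(OCC)OCC | starting material
13 | (2E,4E)-8,8-diethoxy-2-(2-Dr-ethyl)octa-2,4-dien-6-yn-1-ol | CC1=C(CC/C(=C\C=C\C#CC(OCC)OCC)CO)[C@@]2(C)CCCC(C)(C)[C@@H]2CC1 | intermediate
14 | (4E,6E)-9-Dr-7-(hydroxymethyl)nona-4,6-dien-2-ynal | CC1=C(CC/C(=C\C=C\C#CC=O)CO)[C@@]2(C)CCCC(C)(C)[C@@H]2CC1 | intermediate
15 | carbene-bound ynenol, 2-[(4E,6E)-1-hydroxy-9-Dr-7-(hydroxymethyl)nona-4,6-dien-2-yn-1-ylidene]-1,3-bis(2,4,6-trimethylphenyl)-2,3-dihydro-1H-imidazole | CC1=C(CC/C(=C\C=C\C#CC(O)=C3N(c4c(C)cc(C)cc4C)C=CN3c3c(C)cc(C)cc3C)CO)[C@@]2(C)CCCC(C)(C)[C@@H]2CC1 | intermediate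
16 | acyl azolium alkoxide, 2-[(2Z,4E,6E)-9-Dr-7-(hydroxymethyl)-3-(oxidomethyl)nona-2,4,6-trienoyl]-1,3-bis(2,4,6-trimethylphenyl)imidazolium | CC1=C(CC/C(=C\C=C\C(C[O-])=C\C(=O)c3n(c4c(C)cc(C)cc4C)cc[n+]3c3c(C)cc(C)cc3C)CO)[C@@]2(C)CCCC(C)(C)[C@@H]2CC1 | intermediate
17 | 4-[(1E,3E)-6-Dr-4-(hydroxymethyl)hexa-1,3-dien-1-yl]furan-2(5H)-one | CC1=C(CC/C(=C\C=C\C2=CC(=O)OC2)CO)[C@@]2(C)CCCC(C)(C)[C@@H]2CC1 | target

## Step count and risks

Total step count: 8. Longest linear sequence: 7 (steps 1, 2, 3, 5, 6, 7, 8 from (+)-sclareolide).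

**Most likely to fail, 1: step 8.** Formaldehyde has not been used as the electrophile in this annulation. Competing paths are β-protonation of the allenolate followed by esterification by the free hydroxyl, 1,2-addition giving a hydroxymethyl ynone, attack of the allenolate on a second ynal, and carbene-catalysed self-condensation of formaldehyde.
Fallback: it sets out from 11 and rejoins the route at 17. The vinyl chloride 11 is coupled in a Stille reaction (Pd2(dba)3, P(t-Bu)3, CsF, dioxane, 90 °C) with 4-(tributylstannyl)furan-2(5H)-one F1, itself made from commercial 4-bromofuran-2(5H)-one and hexabutylditin (Pd(PPh3)4, toluene, 100 °C). The stannane acts as a β-acyl vinyl anion, so the butenolide β-carbon is again the donor, and 17 is obtained directly.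

**Most likely to fail, 2: step 5.** The precious primary alkyl Grignard reagent must add with the right regiochemistry and anti stereochemistry to a conjugated chloroenynol; β-hydride loss from the alkylcopper and attack on the enyne are possible.
Fallback: it sets out from 4 and rejoins the route at 11. Sodium triethyl phosphonoacetate is C-alkylated with 4 (NaH, DMF, 60 °C) to give ethyl 2-(diethoxyphosphoryl)-4-Dr-butanoate F2. Horner–Wadsworth–Emmons olefination with (E)-3-chloroprop-2-enal (NaH, THF, 0 °C) gives ethyl (2E,4E)-5-chloro-2-(2-Dr-ethyl)penta-2,4-dienoate F3, with the ester trans to the chlorovinyl group as is normal for α-alkyl phosphonoacetates. Reduction with i-Bu2AlH (CH2Cl2, −78 °C) then gives 11.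

**Most likely to fail, 3: step 7.** The acid needed to open a propargylic acetal may ionise the dienylic alcohol, and the dienynal is a sensitive Michael acceptor.
Fallback: it sets out from 11 and rejoins the route at 14, avoiding any acid. Sonogashira coupling of 11 with ethynyltrimethylsilane (PdCl2(PhCN)2, CuI, piperidine) gives (2E,4E)-2-(2-Dr-ethyl)-7-(trimethylsilyl)hepta-2,4-dien-6-yn-1-ol F4. K2CO3 in MeOH removes silicon to give (2E,4E)-2-(2-Dr-ethyl)hepta-2,4-dien-6-yn-1-ol F5. Double deprotonation (n-BuLi, 2.1 equiv, THF, −78 °C), formylation with DMF and inverse quench into cold aqueous KH2PO4 gives 14.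

Further compounds
F1 | step 8 | 4-(tributylstannyl)furan-2(5H)-one | CCCC[Sn](CCCC)(CCCC)C1=CC(=O)OC1
F2 | step 5 | ethyl 2-(diethoxyphosphoryl)-4-Dr-butanoate | CC1=C(CCC(C(=O)OCC)P(=O)(OCC)OCC)[C@@]2(C)CCCC(C)(C)[C@@H]2CC1
F3 | step 5 | ethyl (2E,4E)-5-chloro-2-(2-Dr-ethyl)penta-2,4-dienoate | CC1=C(CC/C(=C\C=C\Cl)C(=O)OCC)[C@@]2(C)CCCC(C)(C)[C@@H]2CC1
F4 | step 7 | (2E,4E)-2-(2-Dr-ethyl)-7-(trimethylsilyl)hepta-2,4-dien-6-yn-1-ol | CC1=C(CC/C(=C\C=C\C#C[Si](C)(C)C)CO)[C@@]2(C)CCCC(C)(C)[C@@H]2CC1
F5 | step 7 | (2E,4E)-2-(2-Dr-ethyl)hepta-2,4-dien-6-yn-1-ol | CC1=C(CC/C(=C\C=C\C#C)CO)[C@@]2(C)CCCC(C)(C)[C@@H]2CC1
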